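**Plan**
1. Target numbering: O1, C2 (CH3), C3 (CHO), C4 (CH2CO2R), C5 (CO2Me), C6 of the 3,4-dihydro-2H-pyran; configuration (2S,3R,4R).
2. Retrosynthesis: cut the side-chain ester (hydroxytyrosol); then C3–CHO together with C2–H (syn addition to a 4H-pyran); then O1–C2 and C4–C5 in one [3+3] event; then the enone C=C (cross-metathesis).
3. Enabling feature: O1–C6H=C5(CO2Me) is the enol of a formylacetate (a C,O-dinucleophile), and C2(CH3)/C3/C4 map onto C=O, Cα and Cβ of a methyl enone.
4. Forward: the enone is made by metathesis; one flask (Michael addition, hemiketal closure, dehydration) builds the pyran ring at the ketone oxidation level of C2; hydroboration–carbonylation, tert-butyl ester cleavage and Mitsunobu esterification finish.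
5. Stereochemistry: C4 from the chiral amine catalyst in the ring-forming step; C2 and C3 from syn delivery of H and CHO to the enol-ether double bond anti to the C4 side chain.

Key step: step 3

Remark: sodium enolate 6 is also sold; the sense of induction in step 3 must be confirmed, both antipodes of the catalyst being equally available.

Step 1
Reactants: 1 but-3-en-2-one (methyl vinyl ketone); 2 tert-butyl but-3-enoate
Product: 3 tert-butyl (3E)-5-oxohex-3-enoate
Conditions: 1 (3 equiv), second-generation Hoveyda–Grubbs catalyst RuCl2(H2IMes)(=CH-C6H4-2-OiPr) (2 mol%), 1,4-benzoquinone (10 mol%), CH2Cl2, 40 °C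
Reagents that add atoms: none
Why: Olefin cross-metathesis of a terminal alkene with an electron-poor vinyl ketone should give the (E)-enone with loss of ethene, the benzoquinone suppressing migration of the double bond.

Step 2
Reactants: 4 methyl acetate; 5 methyl formate
Product: 6 sodium (1E)-3-methoxy-3-oxoprop-1-en-1-olate
Conditions: NaOMe (1.0 equiv), Et2O, 0 → 25 °C; salt filtered off
Reagents that add atoms: sodium methoxide, [Na+].[O-]C
Why: Crossed Claisen condensation, in which methyl formate (no α-hydrogen) formylates the enolate of methyl acetate and precipitation of the stabilised sodium enolate drives the equilibrium.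

Step 3
Reactants: 3 tert-butyl (3E)-5-oxohex-3-enoate; 6 sodium (1E)-3-methoxy-3-oxoprop-1-en-1-olate
Product: 10 methyl (4R)-4-(2-tert-butoxy-2-oxoethyl)-6-methyl-4H-pyran-3-carboxylate, via methyl 3-oxopropanoate 7 (not isolated), via open-chain Michael adduct 8 (not isolated), via cyclic hemiketal 9 (not isolated)
Conditions: 6 (1.2 equiv), CF3CO2H (1.2 equiv), trans-4,5-diphenylimidazolidine-2-carboxylic acid (10 mol%, enantiomer chosen for (4R)-10), CH2Cl2, 25 °C; then TsOH·H2O (5 mol%), 4 Å molecular sieves, toluene, 40 °C
Reagents that add atoms: none
Why: The amine activates enone 3 as an α,β-unsaturated iminium ion and the enol carbon of 7 (set free from 6) adds to its β-carbon on the unshielded face (C4–C5 bond of the target, adduct 8); the enol oxygen of 8, the oxygen that came with 7, then adds to the ketone carbon (O1–C2 bond, hemiketal 9), and TsOH removes the former ketone oxygen as water. The closest known reaction type is the amine-catalysed Michael addition of acidic 1,3-dicarbonyl compounds to benzylideneacetone-type enones with this imidazolidine acid, which likewise ends in a cyclic hemiketal (warfarin), followed by the acid dehydration of a δ-keto enol used in Hantzsch-type 4H-pyran syntheses. The ring closes in the 6-exo-trig mode (O onto C=O), and the elimination should go into the ring because the endocyclic trisubstituted enol ether is the more stable alkene. The only new stereocentre, C4, is set by the catalyst, whose phenyl groups shield one face of the iminium ion; the chosen enantiomer of the acid is expected to give (3S)-8 and hence (4R)-10. The step needs hemiketal closure to win over aldol closure of the methyl ketone onto the formyl group, which the formyl ester should secure by existing almost wholly as its hydrogen-bonded enol; it also needs the acidic CH2 of 3 not to hold the catalyst as a dienamine, which the acid of the catalyst and the acidity of 7 should prevent by reprotonation.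

Step 4
Reactants: 10 methyl (4R)-4-(2-tert-butoxy-2-oxoethyl)-6-methyl-4H-pyran-3-carboxylate
Product: 12 methyl (2S,3R,4R)-4-(2-tert-butoxy-2-oxoethyl)-3-formyl-2-methyl-3,4-dihydro-2H-pyran-5-carboxylate, via B-alkyl-9-borabicyclononane adduct 11 (not isolated)
Conditions: 9-BBN (1.3 equiv), THF, 0 → 50 °C; then CO (1 atm), LiAlH(OtBu)3 (1.1 equiv), −35 → 0 °C; then H2O2, phosphate buffer pH 7, 0 °C
Reagents that add atoms: carbon monoxide, [C-]#[O+]
Why: Hydroboration–carbonylation: 9-BBN should add H–B syn across the electron-rich C5=C6 enol ether of 10 (boron to the carbon β to oxygen) from the face opposite the pseudo-axial C4 side chain, the secondary alkyl group then migrates to CO with retention while the hydride traps the acylborane and buffered peroxide releases the aldehyde, so that H at C2 and CHO at C3 arrive cis to each other and trans to the side chain, the ester-conjugated enol ether being too electron-poor to react.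

Step 5
Reactants: 12 methyl (2S,3R,4R)-4-(2-tert-butoxy-2-oxoethyl)-3-formyl-2-methyl-3,4-dihydro-2H-pyran-5-carboxylate
Product: 13 2-[(2S,3R,4R)-3-formyl-5-(methoxycarbonyl)-2-methyl-3,4-dihydro-2H-pyran-4-yl]acetic acid
Conditions: CF3CO2H–CH2Cl2 (1:3), 0 → 25 °C
Reagents that add atoms: none
Why: Acidolysis of the tert-butyl ester (loss of 2-methylpropene via the tert-butyl cation) should leave the methyl ester, the ester-conjugated enol ether and the aldehyde intact, and no base is present that could open the ring by retro-oxa-Michael reaction at C2 or move C3 out of its favoured trans arrangement.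

Step 6
Reactants: 13 2-[(2S,3R,4R)-3-formyl-5-(methoxycarbonyl)-2-methyl-3,4-dihydro-2H-pyran-4-yl]acetic acid; 14 2-(3,4-dihydroxyphenyl)ethanol (hydroxytyrosol)
Product: 15 methyl (2S,3R,4R)-4-{2-[2-(3,4-dihydroxyphenyl)ethoxy]-2-oxoethyl}-3-formyl-2-methyl-3,4-dihydro-2H-pyran-5-carboxylate
Conditions: 14 (1.1 equiv), PPh3 (1.2 equiv), DIAD (1.2 equiv), THF, 0 → 25 °C
Reagents that add atoms: none
Why: Mitsunobu esterification, in which the primary alcohol of 14 is activated as its alkoxyphosphonium ion and displaced by the carboxylate of 13 while the far less acidic phenols are neither activated nor acylated (known chemoselectivity for phenolic alcohols), and the near-neutral medium should leave C2 and C3 untouched.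

**Compound list**
1 | but-3-en-2-one (methyl vinyl ketone) | CC(=O)C=C | starting material
2 | tert-butyl but-3-enoate | C=CCC(=O)OC(C)(C)C | starting material
3 | tert-butyl (3E)-5-oxohex-3-enoate | CC(=O)/C=C/CC(=O)OC(C)(C)C | intermediate
4 | methyl acetate | COC(C)=O | starting material
5 | methyl formate | COC=O | starting material
6 | sodium (1E)-3-methoxy-3-oxoprop-1-en-1-olate | [Na+].[O-]/C=C/C(=O)OC | intermediate
7 | methyl 3-oxopropanoate (largely the enol) | COC(=O)CC=O | intermediate (not isolated)
8 | 5-tert-butyl 1-methyl (3S)-2-formyl-3-(2-oxopropyl)pentanedioate | COC(=O)C(C=O)[C@@H](CC(C)=O)CC(=O)OC(C)(C)C | intermediate (not isolated)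
9 | methyl (4S)-4-(2-tert-butoxy-2-oxoethyl)-6-hydroxy-6-methyl-5,6-dihydro-4H-pyran-3-carboxylate | COC(=O)C1=COC(C)(O)C[C@H]1CC(=O)OC(C)(C)C | intermediate (not isolated)
10 | methyl (4R)-4-(2-tert-butoxy-2-oxoethyl)-6-methyl-4H-pyran-3-carboxylate | COC(=O)C1=COC(C)=C[C@H]1CC(=O)OC(C)(C)C | intermediate
11 | methyl (2S,3R,4R)-3-(9-borabicyclo[3.3.1]nonan-9-yl)-4-(2-tert-butoxy-2-oxoethyl)-2-methyl-3,4-dihydro-2H-pyran-5-carboxylate | COC(=O)C1=CO[C@@H](C)[C@H](B2C3CCCC2CCC3)[C@H]1CC(=O)OC(C)(C)C | intermediate (not isolated)
12 | methyl (2S,3R,4R)-4-(2-tert-butoxy-2-oxoethyl)-3-formyl-2-methyl-3,4-dihydro-2H-pyran-5-carboxylate | COC(=O)C1=CO[C@@H](C)[C@H](C=O)[C@H]1CC(=O)OC(C)(C)C | intermediate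
13 | 2-[(2S,3R,4R)-3-formyl-5-(methoxycarbonyl)-2-methyl-3,4-dihydro-2H-pyran-4-yl]acetic acid | COC(=O)C1=CO[C@@H](C)[C@H](C=O)[C@H]1CC(=O)O | intermediate
14 | 2-(3,4-dihydroxyphenyl)ethanol (hydroxytyrosol) | OCCc1ccc(O)c(O)c1 | starting material
15 | methyl (2S,3R,4R)-4-{2-[2-(3,4-dihydroxyphenyl)ethoxy]-2-oxoethyl}-3-formyl-2-methyl-3,4-dihydro-2H-pyran-5-carboxylate | COC(=O)C1=CO[C@@H](C)[C@H](C=O)[C@H]1CC(=O)OCCc1ccc(O)c(O)c1 | target

Total steps: 6. Longest linear sequence: 5 (steps 1, 3, 4, 5, 6).

**Steps most likely to fail**

Step 3. The amine may be held as unreactive enamines of 7 or of 3, may give low face selectivity, or the methyl ketone of 8 may close onto the formyl group by aldol reaction. The fallback sets out from 3 and comes back at 8. The formylacetate is brought in as the preformed enamine of a chiral secondary amine, so that no free amine, no free aldehyde and no catalyst turnover are involved. Methyl propiolate and the appropriate enantiomer of 2-(methoxymethyl)pyrrolidine (CH2Cl2, 0 °C) give methyl (2E)-3-[2-(methoxymethyl)pyrrolidin-1-yl]prop-2-enoate F1. Michael addition of F1 to 3 promoted by ZnCl2 (THF, −20 °C), with the auxiliary controlling the face, gives 5-tert-butyl 1-methyl (3S)-2-{[2-(methoxymethyl)pyrrolidin-1-yl]methylidene}-3-(2-oxopropyl)pentanedioate F2. Aqueous acetic acid then hydrolyses the vinylogous carbamate, returns the auxiliary and gives 8, which is closed and dehydrated to 10 as in step 3.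

Step 4. The β-alkoxy organoborane 11 may eliminate with opening of the ring, or the hindered secondary alkyl group may fail to migrate to CO. The fallback sets out from 10 and comes back at 12 (no new compound; F0). It is a catalytic hydroformylation: Rh(acac)(CO)2 with tris(2,4-di-tert-butylphenyl) phosphite, CO/H2 (1:1, 40 bar), toluene, 80 °C. This adds H and CHO in the same syn sense, formyl at the less substituted carbon β to oxygen and anti to the side chain, as known for cyclic enol ethers.

Step 6. The betaine may alkylate or oxidise the catechol, or long exposure may epimerise C3. The fallback sets out from 13 and 14 and comes back at 15 (no new compound; F0). It is an enzymatic esterification with immobilised Candida antarctica lipase B in 2-methylbutan-2-ol over 4 Å molecular sieves at 40 °C, which acylates only the primary aliphatic hydroxyl of 14 under neutral conditions.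

**Further compounds**
F1 | step 3 | methyl (2E)-3-[2-(methoxymethyl)pyrrolidin-1-yl]prop-2-enoate (auxiliary stereochemistry not shown here or in F2) | COCC1CCCN1/C=C/C(=O)OC
F2 | step 3 | 5-tert-butyl 1-methyl (3S)-2-{[2-(methoxymethyl)pyrrolidin-1-yl]methylidene}-3-(2-oxopropyl)pentanedioate | COCC1CCCN1C=C(C(=O)OC)[C@@H](CC(C)=O)CC(=O)OC(C)(C)C
F0 | step 4 | none | none
F0 | step 6 | none | none
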